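**Retrosynthetic overview**
- Endgame: 38 comes from peracid epoxidation of the 1(10)-ene 37. Compound 37 comes from the trans-fused 6,12-lactone 24 by C8 Si→OH exchange, C13 methylenation, C8 angeloylation and desilylation.
- Structural feature: in the ten-membered carbocycle C1–C10, the E-C1=C10 alkene latent in the trans-oxirane stands 1,5 to the oxygen-bearing C6, which is an (E)-cyclodec-5-enone retron. C8–C9 can therefore be cut while C1–C6 is rejoined, contracting the ring to a p-menthane cyclohexanol (ring C1–C6, CH3 on C4, isopropenyl C10/C9/C14 on C1).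
- Hence 19 comes from an anionic oxy-Cope ring expansion of carbinol 16. Its C7(=C8H–Si)–C11=C12 arm comes from ethynyl addition, C-silylation and directed vinylmagnesiation on ketone 9.
- Ketone 9 comes from (R)-carvone: C3 by Luche/Mitsunobu, C6 by allylic oxidation, C4–O by nucleophilic epoxidation and SmI2 opening.
- Ring order: cyclohexane (bought) → ten-membered carbocycle (step 12) → γ-lactone (step 15) → oxirane (step 22).

Key step: step 12

Remark: germacrane numbering (C1–C15) is used for every compound, the six-membered precursors included. α/β refer to the usual germacranolide drawing with H-7 α. TBS = tert-butyldimethylsilyl, TES = triethylsilyl, Bn = benzyl.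
Assumption: benzyl(chloro)dimethylsilane, angelic acid, Eschenmoser's salt and both Grignard solutions are taken as purchasable.

Step 1
Reactants: 1 (R)-(−)-carvone
Product: 2 (1R,5R)-cis-carveol (C3-OH cis to the C1 isopropenyl group)
Conditions: NaBH4, CeCl3·7H2O, MeOH, −20 → 0 °C
Reagents that add atoms: none
Why: Luche 1,2-reduction, in which axial hydride delivery to the half-chair enone with equatorial isopropenyl should give the pseudo-equatorial (3R) allylic alcohol without conjugate reduction.

Step 2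
Reactants: 2 (1R,5R)-cis-carveol
Product: 3 (1S,5R)-trans-carveyl 4-nitrobenzoate
Conditions: 4-O2NC6H4CO2H, PPh3, DIAD, THF, 0 °C → rt
Reagents that add atoms: 4-nitrobenzoic acid, O=C(O)c1ccc(cc1)[N+](=O)[O-]
Why: Mitsunobu reaction, in which SN2 displacement of the oxyphosphonium ion by the acidic carboxylate inverts C3 to the S configuration of the target (trans to isopropenyl); the strong acid partner and low temperature hold back the SN2′ path.

Step 3
Reactants: 3 (1S,5R)-trans-carveyl 4-nitrobenzoate
Product: 4 (1S,5R)-trans-carveol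
Conditions: K2CO3 (cat.), MeOH, rt
Reagents that add atoms: none
Why: Base-catalysed transesterification cleaves the acyl–oxygen bond only, so the C3–O configuration is kept.

Step 4
Reactants: 4 (1S,5R)-trans-carveol
Product: 5 (1S,5R)-trans-carveol TBS ether
Conditions: TBSCl, imidazole, DMF, rt
Reagents that add atoms: tert-butyl(chloro)dimethylsilane, CC(C)(C)[Si](C)(C)Cl
Why: Standard imidazole-promoted O-silylation gives an ether that should withstand oxidants, organometallics and KH and that later steers the C4 face.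

Step 5
Reactants: 5 (1S,5R)-trans-carveol TBS ether
Product: 6 (4S,6R)-4-(TBSO)-3-methyl-6-(prop-1-en-2-yl)cyclohex-2-en-1-one (C6 ketone, C4=C5 alkene)
Conditions: CrO3, 3,5-dimethylpyrazole, CH2Cl2, −20 °C
Reagents that add atoms: chromium trioxide, O=[Cr](=O)=O
Why: Allylic C–H oxidation with the CrO3–dimethylpyrazole complex should take the ring C6 methylene to the enone carbonyl, because its pseudo-axial C6–H overlaps with the ring π bond, whereas C3–H is pseudo-equatorial (OTBS axial through A1,2 strain with the C4 methyl) and the isopropenyl alkene is less electron-rich; the non-basic medium leaves C1 alone.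

Step 6
Reactants: 6 enone
Product: 7 (1R,3R,5S,6S)-5-(TBSO)-6-methyl-3-(prop-1-en-2-yl)-7-oxabicyclo[4.1.0]heptan-2-one (C4–C5 oxirane trans to C3-OTBS)
Conditions: t-BuOOH, Triton B (cat.), THF, 0 °C, short contact
Reagents that add atoms: tert-butyl hydroperoxide, CC(C)(C)OO
Why: Weitz–Scheffer nucleophilic epoxidation, in which t-BuOO− adds axially to C4 on the face anti to the pseudo-axial C3-OTBS and the enolate closes, setting C4 (S) and C5 (R); the isolated isopropenyl alkene is inert to this oxidant, and catalytic base with short contact should spare the enolisable C1.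

Step 7
Reactants: 7 epoxy ketone
Product: 8 (2R,4S,5S)-4-(TBSO)-5-hydroxy-5-methyl-2-(prop-1-en-2-yl)cyclohexan-1-one
Conditions: SmI2 (2.5 equiv), THF–MeOH, −90 °C
Reagents that add atoms: none
Why: Single-electron reduction of an α,β-epoxy ketone, in which the ketyl expels the α (C5) C–O bond and the samarium enolate is protonated in situ, so the tertiary C4–O bond and its configuration are untouched and the cold protic medium should prevent retro-aldol and dehydration.

Step 8
Reactants: 8 β-hydroxy ketone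
Product: 9 (2R,4S,5S)-4-(TBSO)-5-methyl-2-(prop-1-en-2-yl)-5-(TESO)cyclohexan-1-one
Conditions: TESOTf, 2,6-lutidine, CH2Cl2, −78 °C
Reagents that add atoms: triethylsilyl triflate, CC[Si](CC)(CC)OS(=O)(=O)C(F)(F)F
Why: Silyl triflate with a hindered base silylates the tertiary alcohol fast enough in the cold to avoid β-elimination, enol silane formation and C1 epimerisation.

Step 9
Reactants: 9 bis-silyl ketone; 10 ethynylmagnesium bromide
Product: 11 (1R,2R,4S,5S)-4-(TBSO)-1-ethynyl-5-methyl-2-(prop-1-en-2-yl)-5-(TESO)cyclohexan-1-ol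
Conditions: 10, anhydrous CeCl3, THF, −78 °C; then H2O (pH 7 buffer)
Reagents that add atoms: ethynylmagnesium bromide 10, C#C[Mg]Br
Why: Weakly basic organocerium 1,2-addition avoids enolisation and loss of the β-silyloxy group; in the chair with equatorial isopropenyl and C4 methyl the axial C4-OTES closes the axial trajectory, so the acetylide should enter equatorially, trans to isopropenyl, leaving the C6-OH axial (6R).

Step 10
Reactants: 11 ethynyl carbinol
Product: 13 (1R,2R,4S,5S)-1-{[benzyl(dimethyl)silyl]ethynyl} carbinol (otherwise as 11), via dilithio alkoxide-acetylide 12 (not isolated)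
Conditions: n-BuLi (2.1 equiv), THF, −78 → −20 °C; BnMe2SiCl (1.0 equiv), −78 → 0 °C; then H2O
Reagents that add atoms: benzyl(chloro)dimethylsilane, C[Si](C)(Cl)Cc1ccccc1
Why: Double deprotonation and C-selective silylation, since the unhindered acetylide carbon outruns the crowded tertiary alkoxide for one equivalent of chlorosilane; no stereocentre is involved.

Step 11
Reactants: 13 silylalkynyl carbinol; 14 vinylmagnesium bromide
Product: 16 (1R,2R,4S,5S)-1-[(1E)-1-(benzyldimethylsilyl)buta-1,3-dien-2-yl]-4-(TBSO)-5-methyl-2-(prop-1-en-2-yl)-5-(TESO)cyclohexan-1-ol, via oxamagnesacycle 15 (not isolated)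
Conditions: 14 (6 equiv), THF–toluene, 85 °C; then H2O (pH 7 buffer), 0 °C
Reagents that add atoms: vinylmagnesium bromide 14, C=C[Mg]Br
Why: Alkoxide-directed anti-carbomagnesiation of a propargylic alcohol, in which vinyl goes to C7 and magnesium to C8, where it is stabilised by the α-silicon and held in the five-membered O–Mg–C chelate 15 (the sink even if the α-silyl alkenylmagnesium isomerises), so protonolysis should leave H cis and silicon trans to C6.

Step 12
Reactants: 16 dienyl(isopropenyl)cyclohexanol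
Product: 19 (2S,3R,5E,8S,9S)-3-[benzyl(dimethyl)silyl]-8-(TBSO)-2-ethenyl-5,9-dimethyl-9-(TESO)cyclodec-5-en-1-one (germacrane: C6 ketone; 7β-vinyl/7α-H; 8β-Si; E-C1=C10), via potassium alkoxide 17 (not isolated), via potassium dienolate 18 (not isolated)
Conditions: KH, 18-crown-6, THF, 0 °C → rt; cannulated into AcOH–THF, −78 °C
Reagents that add atoms: none
Why: KH/18-crown-6 turns 16 into the naked alkoxide 17, whose C9=C10–C1–C6–C7=C8 array undergoes a concerted, charge-accelerated [3,3]-sigmatropic shift (anionic oxy-Cope rearrangement) that forms C8–C9, breaks C1–C6 and ends irreversibly in the conjugated dienolate 18; the closest known reaction type is the ring expansion of trans-1,2-dialkenylcyclohexanols to (E)-cyclodec-5-enones. The ten-membered carbocycle thus arises by a four-atom ring enlargement, the cyclohexane opening across C1–C6 in the same event that ties the two side arms together, not by an end-to-end cyclisation. The two equatorial alkenyl groups can overlap only in a chair array with H-1 and O-6 axial, which delivers the E-C1=C10 alkene and an enolate whose ring bonds to C5 and C8 are trans; silicon, being trans to C6 on the vinylsilane, lies equatorial, so C9 bonds suprafacially to the C8 face that places silicon 8β (R), the C1/C6 centres being traded for C8. C7 is fixed in the quench: the inner face of the tetrasubstituted enolate is covered by the ring, neither O–K nor the vinyl group should turn through the ring in the cold, and dienolates are protonated kinetically at the α-carbon, so the proton reaches C7 from outside and gives 7α-H (S) with the vinyl group out of conjugation. The step needs chair over boat, one enolate face and α- over γ-protonation, which are secured by the trans-diequatorial arms, the E-vinylsilane geometry and the fast inverse quench into excess acid. Silicon tolerates the step because it is remote from the alkoxide (no 1,4-shift), a β-silyl enolate has no leaving group, and any TES exchange between the syn-diaxial O-4 and O-6 is reversible and drained through 17.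

Step 13
Reactants: 19 cyclodecenone
Product: 20 6α-alcohol (6R; 6β-H, 7α-H; otherwise as 19)
Conditions: DIBAL-H, CH2Cl2, −78 °C (crude 19, at once); aq. Rochelle salt
Reagents that add atoms: none
Why: Peripheral hydride attack on a medium-ring ketone, in which the ring covers the inner carbonyl face and the hydride should arrive from outside, past H-7 and anti to the vinyl group (Felkin–Anh with vinyl perpendicular), giving the 6α-OH needed for the trans-lactone; the cold, non-basic reagent preserves the labile C7 centre.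

Step 14
Reactants: 20 6α-alcohol
Product: 22 6α,12-diol (C7 side chain CH2CH2OH), via B-alkyl-9-BBN adduct 21 (not isolated)
Conditions: 9-BBN (excess), THF, 0 °C → rt; then aq. NaOH, 30% H2O2, 0 °C
Reagents that add atoms: hydrogen peroxide, OO
Why: Hydroboration–oxidation, in which 9-BBN selects the monosubstituted vinyl group over the trisubstituted C1=C10 alkene and places boron on terminal C12; the tetraorganosilane and both silyl ethers are inert to cold alkaline peroxide.

Step 15
Reactants: 22 6α,12-diol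
Product: 24 trans-fused 6α,12-lactone (C11 = CH2; 8β-SiMe2Bn; 3β-OTBS; 4α-OTES; E-C1=C10), via lactol 23 (not isolated)
Conditions: TEMPO (cat.), PhI(OAc)2, CH2Cl2, rt
Reagents that add atoms: none
Why: Oxoammonium-mediated oxidative lactonisation of a 1,4-diol, in which the primary alcohol is oxidised first, the aldehyde closes with O-6 to the five-membered lactol 23, and this is oxidised on; with silicon instead of oxygen on C8 only the 6,12-closure exists, and C6/C7 are untouched, so the ring fusion is trans.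

Step 16
Reactants: 24 silyl lactone
Product: 26 8β-hydroxy 6α,12-lactone (8R), via silanol 25 (not isolated)
Conditions: TBAF (1.2 equiv), THF, 0 °C, 10 min; then KHCO3, 30% H2O2, MeOH–THF, rt → 40 °C
Reagents that add atoms: hydrogen peroxide, OO
Why: Tamao–Fleming oxidation of a benzyldimethylsilyl group, in which fluoride expels benzyl as toluene within minutes, faster than it should attack the neopentyl-type C3-OTBS and tertiary C4-OTES ethers, and silanol 25 is oxidised by a 1,2-shift of C8 from Si to O with retention; the bicarbonate medium restrains acyl migration to O-8 and ignores the isolated alkene.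

Step 17
Reactants: 26 8β-hydroxy lactone
Product: 27 8β-OTMS lactone
Conditions: TMSCl, imidazole, CH2Cl2, 0 °C
Reagents that add atoms: chlorotrimethylsilane, C[Si](C)(C)Cl
Why: Transient O-silylation keeps a C8 alkoxide from forming in the next step, where it could attack C12 and shift the lactone to the 8,12-position.

Step 18
Reactants: 27 8β-OTMS lactone; 28 Eschenmoser's salt
Product: 30 11-(dimethylaminomethyl) lactone (11β-H), via lithium enolate 29 (not isolated)
Conditions: LDA, THF, −78 °C; then 28, −78 → 0 °C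
Reagents that add atoms: Eschenmoser's salt 28, C[N+](C)=C.[I-]
Why: Mannich reaction of a lactone enolate with a preformed iminium salt brings in C13; the electrophile should approach C11 anti to the C7–C8 bond, but this centre is erased in the next step.

Step 19
Reactants: 30 Mannich base
Product: 33 8β-hydroxy α-methylene 6α,12-lactone (3β-OTBS; 4α-OTES; E-C1=C10), via ammonium iodide 31 (not isolated), via TMS-protected methylene lactone 32 (not isolated)
Conditions: MeI, CH2Cl2, rt; aq. NaHCO3–CH2Cl2, rt; then aq. citric acid, THF, 0 °C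
Reagents that add atoms: none
Why: N-quaternisation followed by mild-base E1cB (Hofmann-type) elimination creates the C11=C13 alkene, and dilute acid removes only the labile secondary TMS ether; oxa-Michael closure of O-8 onto C13 would be 5-endo-trig and is not expected.

Step 20
Reactants: 33 8β-hydroxy α-methylene lactone; 34 angelic acid
Product: 36 8β-angelate bis-silyl ether, via mixed anhydride 35 (not isolated)
Conditions: 34, 2,4,6-Cl3C6H2COCl, Et3N, toluene, rt; then 33, 75 °C (no DMAP)
Reagents that add atoms: angelic acid 34, C/C=C(/C)C(=O)O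
Why: Yamaguchi mixed-anhydride esterification run thermally without a nucleophilic catalyst avoids the addition–elimination path that turns angelate into tiglate, so the Z geometry should be kept; C8-OH is the only free hydroxyl.

Step 21
Reactants: 36 8β-angelate bis-silyl ether
Product: 37 3β,4α-dihydroxy-8β-angeloyloxygermacra-1(10)E,11(13)-dien-6α,12-olide
Conditions: HF·pyridine, pyridine, THF, 0 °C → rt
Reagents that add atoms: none
Why: Buffered fluoride desilylation removes both silyl ethers under conditions too weakly acidic and non-nucleophilic to touch the methylene lactone, the angelate or the ring alkene.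

Step 22
Reactants: 37 1(10)-ene diol
Product: 38 argophyllin A (1β,10α-epoxy-3β,4α-dihydroxy-8β-angeloyloxygermacr-11(13)-en-6α,12-olide; 1R,3S,4S,6R,8R,10R, 7α-H)
Conditions: m-CPBA, NaHCO3, CH2Cl2, −20 → 0 °C
Reagents that add atoms: m-chloroperbenzoic acid, O=C(OO)c1cccc(Cl)c1
Why: Prilezhaev epoxidation, in which the electron-rich C1=C10 alkene reacts far faster than the two acceptor-substituted alkenes and, because it turns freely through the ring (H-1 inside), the face is chosen by the lactone-anchored conformer with C14 on the β side usual for 6α,12-germacranolides, whose exposed face, also reached by a peracid hydrogen-bonded to the 3β-OH, should give the 1β,10α trans-epoxide; the buffer prevents transannular opening by O-3/O-4.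

**Compound list**
1 | (R)-(−)-carvone | [C@H]1(C(C)=C)CC(=O)C(C)=CC1 | starting material
2 | (1R,5R)-cis-carveol | [C@H]1(C(C)=C)C[C@@H](O)C(C)=CC1 | intermediate
3 | (1S,5R)-trans-carveyl 4-nitrobenzoate | [C@H]1(C(C)=C)C[C@H](OC(=O)c2ccc(cc2)[N+](=O)[O-])C(C)=CC1 | intermediate
4 | (1S,5R)-trans-carveol | [C@H]1(C(C)=C)C[C@H](O)C(C)=CC1 | intermediate
5 | (1S,5R)-trans-carveol TBS ether | [C@H]1(C(C)=C)C[C@H](O[Si](C)(C)C(C)(C)C)C(C)=CC1 | intermediate
6 | (4S,6R)-4-(TBSO)-3-methyl-6-(prop-1-en-2-yl)cyclohex-2-en-1-one | [C@H]1(C(C)=C)C[C@H](O[Si](C)(C)C(C)(C)C)C(C)=CC1=O | intermediate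
7 | (1R,3R,5S,6S)-5-(TBSO)-6-methyl-3-(prop-1-en-2-yl)-7-oxabicyclo[4.1.0]heptan-2-one | [C@H]1(C(C)=C)C[C@H](O[Si](C)(C)C(C)(C)C)[C@@]2(C)O[C@H]2C1=O | intermediate
8 | (2R,4S,5S)-4-(TBSO)-5-hydroxy-5-methyl-2-(prop-1-en-2-yl)cyclohexan-1-one | [C@H]1(C(C)=C)C[C@H](O[Si](C)(C)C(C)(C)C)[C@@](C)(O)CC1=O | intermediate
9 | (2R,4S,5S)-4-(TBSO)-5-methyl-2-(prop-1-en-2-yl)-5-(TESO)cyclohexan-1-one | [C@H]1(C(C)=C)C[C@H](O[Si](C)(C)C(C)(C)C)[C@@](C)(O[Si](CC)(CC)CC)CC1=O | intermediate
10 | ethynylmagnesium bromide | C#C[Mg]Br | starting material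
11 | (1R,2R,4S,5S)-4-(TBSO)-1-ethynyl-5-methyl-2-(prop-1-en-2-yl)-5-(TESO)cyclohexan-1-ol | [C@H]1(C(C)=C)C[C@H](O[Si](C)(C)C(C)(C)C)[C@@](C)(O[Si](CC)(CC)CC)C[C@]1(O)C#C | intermediate
12 | dilithio alkoxide-acetylide of 11 | [C@H]1(C(C)=C)C[C@H](O[Si](C)(C)C(C)(C)C)[C@@](C)(O[Si](CC)(CC)CC)C[C@]1([O-])C#[C-].[Li+].[Li+] | intermediate
13 | (1R,2R,4S,5S)-1-{[benzyl(dimethyl)silyl]ethynyl}-4-(TBSO)-5-methyl-2-(prop-1-en-2-yl)-5-(TESO)cyclohexan-1-ol | [C@H]1(C(C)=C)C[C@H](O[Si](C)(C)C(C)(C)C)[C@@](C)(O[Si](CC)(CC)CC)C[C@]1(O)C#C[Si](C)(C)Cc2ccccc2 | intermediate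
14 | vinylmagnesium bromide | C=C[Mg]Br | starting material
15 | five-membered oxamagnesacycle (O6–Mg–C8, vinyl on C7) | [C@H]1(C(C)=C)C[C@H](O[Si](C)(C)C(C)(C)C)[C@@](C)(O[Si](CC)(CC)CC)C[C@]1(O[Mg]2)C(C=C)=C2[Si](C)(C)Cc3ccccc3 | intermediate
16 | (1R,2R,4S,5S)-1-[(1E)-1-(benzyldimethylsilyl)buta-1,3-dien-2-yl]-4-(TBSO)-5-methyl-2-(prop-1-en-2-yl)-5-(TESO)cyclohexan-1-ol | [C@H]1(C(C)=C)C[C@H](O[Si](C)(C)C(C)(C)C)[C@@](C)(O[Si](CC)(CC)CC)C[C@]1(O)/C(C=C)=C/[Si](C)(C)Cc2ccccc2 | intermediate
17 | potassium alkoxide of 16 | [C@H]1(C(C)=C)C[C@H](O[Si](C)(C)C(C)(C)C)[C@@](C)(O[Si](CC)(CC)CC)C[C@]1([O-])/C(C=C)=C/[Si](C)(C)Cc2ccccc2.[K+] | intermediate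
18 | potassium dienolate of the ten-membered ring (C5 and C8 trans across C6=C7; E-C1=C10; 8β-Si) | [K+].[O-]/C1=C(/C=C)[C@H]([Si](C)(C)Cc2ccccc2)C/C(C)=C/C[C@H](O[Si](C)(C)C(C)(C)C)[C@@](C)(O[Si](CC)(CC)CC)C1 | intermediate
19 | (2S,3R,5E,8S,9S)-3-[benzyl(dimethyl)silyl]-8-(TBSO)-2-ethenyl-5,9-dimethyl-9-(TESO)cyclodec-5-en-1-one | O=C1C[C@](C)(O[Si](CC)(CC)CC)[C@@H](O[Si](C)(C)C(C)(C)C)C/C=C(\C)C[C@@H]([Si](C)(C)Cc2ccccc2)[C@H]1C=C | intermediate
20 | 6α-alcohol (6R) of 19 | O[C@@H]1C[C@](C)(O[Si](CC)(CC)CC)[C@@H](O[Si](C)(C)C(C)(C)C)C/C=C(\C)C[C@@H]([Si](C)(C)Cc2ccccc2)[C@H]1C=C | intermediate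
21 | C12 B-alkyl-9-BBN adduct of 20 | O[C@@H]1C[C@](C)(O[Si](CC)(CC)CC)[C@@H](O[Si](C)(C)C(C)(C)C)C/C=C(\C)C[C@@H]([Si](C)(C)Cc2ccccc2)[C@H]1CCB2C3CCCC2CCC3 | intermediate
22 | 6α,12-diol | O[C@@H]1C[C@](C)(O[Si](CC)(CC)CC)[C@@H](O[Si](C)(C)C(C)(C)C)C/C=C(\C)C[C@@H]([Si](C)(C)Cc2ccccc2)[C@H]1CCO | intermediate
23 | 6α,12-lactol (anomers at C12) | C1C(O)O[C@@H]2C[C@](C)(O[Si](CC)(CC)CC)[C@@H](O[Si](C)(C)C(C)(C)C)C/C=C(\C)C[C@@H]([Si](C)(C)Cc3ccccc3)[C@@H]12 | intermediate
24 | trans-fused 6α,12-lactone, 8β-SiMe2Bn, C11 = CH2 | C1C(=O)O[C@@H]2C[C@](C)(O[Si](CC)(CC)CC)[C@@H](O[Si](C)(C)C(C)(C)C)C/C=C(\C)C[C@@H]([Si](C)(C)Cc3ccccc3)[C@@H]12 | intermediate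
25 | 8β-(hydroxydimethylsilyl) lactone (silanol) | C1C(=O)O[C@@H]2C[C@](C)(O[Si](CC)(CC)CC)[C@@H](O[Si](C)(C)C(C)(C)C)C/C=C(\C)C[C@@H]([Si](C)(C)O)[C@@H]12 | intermediate
26 | 8β-hydroxy 6α,12-lactone | C1C(=O)O[C@@H]2C[C@](C)(O[Si](CC)(CC)CC)[C@@H](O[Si](C)(C)C(C)(C)C)C/C=C(\C)C[C@@H](O)[C@@H]12 | intermediate
27 | 8β-OTMS 6α,12-lactone | C1C(=O)O[C@@H]2C[C@](C)(O[Si](CC)(CC)CC)[C@@H](O[Si](C)(C)C(C)(C)C)C/C=C(\C)C[C@@H](O[Si](C)(C)C)[C@@H]12 | intermediate
28 | Eschenmoser's salt (N,N-dimethylmethyleneiminium iodide) | C[N+](C)=C.[I-] | starting material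
29 | lithium enolate of 27 | [Li+].C1=C([O-])O[C@@H]2C[C@](C)(O[Si](CC)(CC)CC)[C@@H](O[Si](C)(C)C(C)(C)C)C/C=C(\C)C[C@@H](O[Si](C)(C)C)[C@@H]12 | intermediate
30 | 11-(dimethylaminomethyl) lactone (11β-H) | CN(C)C[C@@H]1C(=O)O[C@@H]2C[C@](C)(O[Si](CC)(CC)CC)[C@@H](O[Si](C)(C)C(C)(C)C)C/C=C(\C)C[C@@H](O[Si](C)(C)C)[C@@H]12 | intermediate
31 | trimethylammonium iodide of 30 | C[N+](C)(C)C[C@@H]1C(=O)O[C@@H]2C[C@](C)(O[Si](CC)(CC)CC)[C@@H](O[Si](C)(C)C(C)(C)C)C/C=C(\C)C[C@@H](O[Si](C)(C)C)[C@@H]12.[I-] | intermediate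
32 | 8β-OTMS α-methylene lactone | C=C1C(=O)O[C@@H]2C[C@](C)(O[Si](CC)(CC)CC)[C@@H](O[Si](C)(C)C(C)(C)C)C/C=C(\C)C[C@@H](O[Si](C)(C)C)[C@@H]12 | intermediate
33 | 8β-hydroxy α-methylene 6α,12-lactone | C=C1C(=O)O[C@@H]2C[C@](C)(O[Si](CC)(CC)CC)[C@@H](O[Si](C)(C)C(C)(C)C)C/C=C(\C)C[C@@H](O)[C@@H]12 | intermediate
34 | angelic acid, (Z)-2-methylbut-2-enoic acid | C/C=C(/C)C(=O)O | starting material
35 | angelic 2,4,6-trichlorobenzoic anhydride | C/C=C(/C)C(=O)OC(=O)c1c(Cl)cc(Cl)cc1Cl | intermediate
36 | 8β-angelate, 3β-OTBS, 4α-OTES | C=C1C(=O)O[C@@H]2C[C@](C)(O[Si](CC)(CC)CC)[C@@H](O[Si](C)(C)C(C)(C)C)C/C=C(\C)C[C@@H](OC(=O)/C(C)=C\C)[C@@H]12 | intermediate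
37 | 3β,4α-dihydroxy-8β-angeloyloxygermacra-1(10)E,11(13)-dien-6α,12-olide | C=C1C(=O)O[C@@H]2C[C@](C)(O)[C@@H](O)C/C=C(\C)C[C@@H](OC(=O)/C(C)=C\C)[C@@H]12 | intermediate
38 | argophyllin A | C=C1C(=O)O[C@@H]2C[C@](C)(O)[C@@H](O)C[C@H]3O[C@]3(C)C[C@@H](OC(=O)/C(C)=C\C)[C@@H]12 | target

**Step count and risks**

Total step count: 22. Longest linear sequence: 22 steps (1 → 38).

**1. Step 11 (directed carbomagnesiation).**
- What may go wrong: the addition to the hindered, silyl-capped alkyne may be too slow or lose regiocontrol, and long heating of the magnesium alkoxide may let the TES group migrate.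
- Fallback from 11, back at 16 (steps 10 and 11 are bypassed): tributylstannyllithium and benzyl(chloro)dimethylsilane give (benzyldimethylsilyl)tributylstannane F1. Pd(PPh3)4-catalysed syn-silastannation of the terminal alkyne of 11 places silicon on terminal C8 and tin on internal C7, giving the (Z)-1-silyl-2-stannylalkene F2, in which silicon is already trans to C6. A copper-assisted Stille coupling of F2 with vinyl bromide exchanges tin for vinyl with retention and gives 16.

**2. Step 12 (oxy-Cope rearrangement and C7 protonation).**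
- What may go wrong: proton transfer may go to C12 instead of C7, the vinyl ketone may drift into conjugation or epimerise at C7 during quench and handling, and the enolate face may leak at the temperature of the rearrangement.
- Fallback from 16, back at 22: the rearrangement is run as before, but dienolate 18 is silylated on oxygen with TMSCl at −78 °C to the trimethylsilyl dienol ether F3. 9-BBN adds only to its terminal C11=C12 bond, and buffered (pH 7) peroxide oxidation gives the hydroxyethyl silyl enol ether F4, which has no γ-position left to protonate. Cold aqueous citric acid protonates C7 from the open face and releases the hydroxy ketone F5, which cannot conjugate. DIBAL-H reduction as in step 13 then gives diol 22.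

**3. Step 13 (C6 reduction).**
- What may go wrong: facial selectivity may be poor or reversed, because the carbonyl group can turn within the ring and a conformer with the C7–C8 bond perpendicular to C=O exposes the other face.
- Fallback from 19, back at 24: the lactone C6–O bond is made with inversion instead of retention. Reduction under the conditions that favour the other face gives the 6-epi alcohol F6, and MsCl/Et3N gives the mesylate F7. 9-BBN followed by buffered peroxide gives the hydroxy mesylate F8, and TEMPO/PhI(OAc)2 in MeCN–H2O gives the mesyloxy acid F9. Cs2CO3 in DMF closes the ring by 5-exo-tet SN2 attack of the carboxylate on C6, giving the trans-lactone 24.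

**Further compounds**
F1 | step 11 | (benzyldimethylsilyl)tributylstannane | CCCC[Sn](CCCC)(CCCC)[Si](C)(C)Cc1ccccc1
F2 | step 11 | (Z)-1-silyl-2-stannylalkene (C7-SnBu3, C8-SiMe2Bn, Si trans to C6) | [C@H]1(C(C)=C)C[C@H](O[Si](C)(C)C(C)(C)C)[C@@](C)(O[Si](CC)(CC)CC)C[C@]1(O)/C([Sn](CCCC)(CCCC)CCCC)=C/[Si](C)(C)Cc2ccccc2
F3 | step 12 | trimethylsilyl dienol ether of the ten-membered ring | C[Si](C)(C)O/C1=C(/C=C)[C@H]([Si](C)(C)Cc2ccccc2)C/C(C)=C/C[C@H](O[Si](C)(C)C(C)(C)C)[C@@](C)(O[Si](CC)(CC)CC)C1
F4 | step 12 | hydroxyethyl silyl enol ether | C[Si](C)(C)O/C1=C(/CCO)[C@H]([Si](C)(C)Cc2ccccc2)C/C(C)=C/C[C@H](O[Si](C)(C)C(C)(C)C)[C@@](C)(O[Si](CC)(CC)CC)C1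
F5 | step 12 | hydroxy ketone (C6 ketone, 7α-H, C12-OH) | O=C1C[C@](C)(O[Si](CC)(CC)CC)[C@@H](O[Si](C)(C)C(C)(C)C)C/C=C(\C)C[C@@H]([Si](C)(C)Cc2ccccc2)[C@H]1CCO
F6 | step 13 | 6-epi alcohol (6β-OH) | O[C@H]1C[C@](C)(O[Si](CC)(CC)CC)[C@@H](O[Si](C)(C)C(C)(C)C)C/C=C(\C)C[C@@H]([Si](C)(C)Cc2ccccc2)[C@H]1C=C
F7 | step 13 | 6β-mesylate | CS(=O)(=O)O[C@H]1C[C@](C)(O[Si](CC)(CC)CC)[C@@H](O[Si](C)(C)C(C)(C)C)C/C=C(\C)C[C@@H]([Si](C)(C)Cc2ccccc2)[C@H]1C=C
F8 | step 13 | hydroxy mesylate (C12-OH) | CS(=O)(=O)O[C@H]1C[C@](C)(O[Si](CC)(CC)CC)[C@@H](O[Si](C)(C)C(C)(C)C)C/C=C(\C)C[C@@H]([Si](C)(C)Cc2ccccc2)[C@H]1CCO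
F9 | step 13 | mesyloxy acid (C12 carboxylic acid) | CS(=O)(=O)O[C@H]1C[C@](C)(O[Si](CC)(CC)CC)[C@@H](O[Si](C)(C)C(C)(C)C)C/C=C(\C)C[C@@H]([Si](C)(C)Cc2ccccc2)[C@H]1CC(=O)O
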